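Cuts (retrosynthesis): both angelate O–acyl bonds; C1–O back to a C1 ketone and then to a C1 ester; C1–C10 (retro-Wolff, which puts a carbonyl carbon back between C1 and C10); C9=C10 and C2–C3 (aldol and Michael); C3=C9 (metathesis); C7–C8 and C4–C5 (Grignard additions).
Feature that allows the key step: ring A, the cyclopentene C1–C2–C3–C9=C10 with isopropyl on C10 and quaternary C3, is a Robinson-type cyclohexenone that lacks only its carbonyl carbon.
Forward: the chain C3–C9 is joined from three small pieces. Ring B (seven-membered, C3–C9) closes by metathesis, a six-membered enone ring is annulated onto C3/C9, and light contracts it to ring A. The extruded carbon is then cleaved off to leave C1=O, and the esters come last.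
Stereochemistry: C5 and C6 come from one Sharpless kinetic resolution (C5 is only a relay and ends as the ketone), C3 from a chiral-imine Michael addition, and C1 from a CBS reduction. The Z alkenes are bought with angelic acid.

Key step: step 11

Numbering and faces (target atoms, used for all compounds): C1 carbinol carbon of ring A, C2 CH2, C3 quaternary fusion carbon, C4 CH2, C5 ketone, C6 tertiary carbinol carbon, C7 and C8 CH2, C9 fusion alkene carbon, C10 alkene carbon with isopropyl. The target is (1S,3R,6S). α is the face that carries the C3 methyl group and the oxygens on C1, C5 and C6. The C6 methyl group is β.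
Assumption: stereocentres that are erased later (C3 and C9 in 9–11, C1 in 24–26) are drawn as the isomer expected from attack on the more open face; the other isomer would serve equally.

Step 1
Reactants: 1 methacrolein; 2 (2-methylallyl)magnesium chloride
Product: 3 (±)-2,5-dimethylhexa-1,5-dien-3-ol
Conditions: THF, −78 → 0 °C; aq NH4Cl
Reagents that add atoms: none
Why: 1,2-addition of an allylic Grignard reagent to an enal forms C4–C5 and gives the racemic secondary allylic alcohol, whose carbinol centre is resolved in the next step.

Step 2
Reactants: 3 (±)-2,5-dimethylhexa-1,5-dien-3-ol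
Product: 4 (1R)-3-methyl-1-[(2S)-2-methyloxiran-2-yl]but-3-en-1-ol
Conditions: Ti(OiPr)4 (cat.), D-(−)-diisopropyl tartrate, t-BuOOH (0.45 equiv), 4 Å MS, CH2Cl2, −20 °C
Reagents that add atoms: tert-butyl hydroperoxide, CC(C)(C)OO
Why: Sharpless kinetic resolution, in which the D-(−)-tartrate catalyst epoxidises the fast-reacting (R)-alcohol at its allylic (not its homoallylic) alkene to the erythro epoxy alcohol, so that C5 (R) and C6 (S) are set together while the (S)-alcohol stays behind and is separated.

Step 3
Reactants: 4 epoxy alcohol; 5 allylmagnesium chloride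
Product: 6 (4R,5S)-2,5-dimethylnona-1,8-diene-4,5-diol
Conditions: 5 (2.5 equiv), CuI (10 mol %), THF, −30 → 0 °C; aq NH4Cl
Reagents that add atoms: none
Why: Copper-catalysed SN2 opening of a 2,2-disubstituted epoxide by a Grignard reagent occurs at the open CH2 terminus (C7) and forms C7–C8, so the C6–O bond and both stereocentres stay untouched; the first equivalent of 5 only deprotonates the hydroxyl group.

Step 4
Reactants: 6 diene diol
Product: 7 (4S,5R)-4-(but-3-enyl)-2,2,4-trimethyl-5-(2-methylallyl)-1,3-dioxolane
Conditions: 2,2-dimethoxypropane, PPTS (cat.), CH2Cl2, rt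
Reagents that add atoms: 2,2-dimethoxypropane, COC(C)(C)OC
Why: Acid-catalysed transketalisation ties the erythro diol into a dioxolane with its two alkenyl arms cis, which shields both oxygens from the basic and reducing steps ahead and pre-organises the diene for ring closure.

Step 5
Reactants: 7 diene acetonide
Product: 8 ring-B cycloheptene (C3=C9; methyl on C3) with the cis-fused 5α,6α-acetonide
Conditions: second-generation Grubbs catalyst (5 mol %), CH2Cl2 (0.005 M), reflux
Reagents that add atoms: none
Why: Ring-closing metathesis loads on the monosubstituted alkene and closes on the 1,1-disubstituted one with loss of ethene, a well-tried way to trisubstituted cycloheptenes.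

Step 6
Reactants: 8 cycloheptene acetonide
Product: 10 C9β-cycloheptanol (C3 methyl α; 5α/6α-acetonide), via alkylborane 9 (not isolated)
Conditions: BH3·THF, THF, 0 °C → rt; then NaOH, H2O2
Reagents that add atoms: hydrogen peroxide, OO; borane (THF complex), B (boron is found only in 9)
Why: Hydroboration–oxidation places boron on the less substituted alkene carbon C9 by syn addition, expected on the β face away from the dioxolane, and oxidation with retention gives the alcohol; the new centres C3 and C9 are of no consequence.

Step 7
Reactants: 10 cycloheptanol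
Product: 11 2-methylcycloheptanone of ring B (C9=O; C3-H; 5α,6α-acetonide)
Conditions: Dess–Martin periodinane, CH2Cl2, rt
Reagents that add atoms: none
Why: Dess–Martin oxidation turns the secondary alcohol into the ketone under near-neutral conditions that leave the acetonide intact.

Step 8
Reactants: 11 cycloheptanone; 12 (R)-1-phenylethylamine; 13 5-methylhex-1-en-3-one
Product: 16 C3-quaternary 1,5-diketone (C3 methyl α; 5-methyl-3-oxohexyl chain β; 5α/6α-acetonide), via imine 14 (not isolated), via adduct imine 15 (not isolated)
Conditions: 12, toluene, reflux (Dean–Stark); then 13, THF, 40 °C; then 20% aq AcOH, rt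
Reagents that add atoms: water, O
Why: In this asymmetric Michael addition of a chiral imine, 14 reacts through its more substituted secondary enamine tautomer (C3=C9), which erases the old C3 centre and confines attack to C3; the enone is taken up in a compact aza-ene-like transition state on the face not shielded by the phenyl group of the (R)-auxiliary (the sense known for 2-methylcycloalkanone imines), here the β face away from the dioxolane oxygens, so that C2–C3 forms and quaternary C3 keeps its methyl group α.

Step 9
Reactants: 16 1,5-diketone
Product: 18 bicyclic enone (six-membered ring fused to ring B; C9=C10; isopropyl on C10; 5α/6α-acetonide), via ketol 17 (not isolated)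
Conditions: KOH, EtOH, reflux
Reagents that add atoms: none
Why: In this intramolecular aldol condensation (second half of a Robinson annulation), only attack of the C10 enolate on the C9 ketone gives a six-membered ring that can dehydrate, so under equilibrating conditions the reversible side aldols drain into the conjugated tetrasubstituted enone.

Step 10
Reactants: 18 bicyclic enone; 19 4-acetamidobenzenesulfonyl azide
Product: 21 α′-diazo enone (diazo group on C1), via trifluoroacetyl enone 20 (not isolated)
Conditions: LiHMDS, THF, −78 °C; CF3CO2CH2CF3; then 19, Et3N, H2O (1 equiv), MeCN, rt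
Reagents that add atoms: 2,2,2-trifluoroethyl trifluoroacetate, O=C(OCC(F)(F)F)C(F)(F)F (its CF3CO group is found only in 20)
Why: In this detrifluoroacetylative Regitz diazo transfer the kinetic α′-enolate (C1) is trifluoroacetylated, and the activated dicarbonyl compound takes the diazo group from the sulfonyl azide and hands its trifluoroacetyl group to the sulfonamide nitrogen, a sequence that suits enones which fail in direct transfer.

Step 11
Reactants: 21 α′-diazo enone; 22 methanol
Product: 24 hydroazulene C1 methyl ester (C9=C10; isopropyl on C10; 5α/6α-acetonide; ester drawn α), via vinylketene 23 (not isolated)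
Conditions: hν (medium-pressure Hg lamp, Pyrex filter), MeOH, 0 °C → rt
Reagents that add atoms: none
Why: Excitation of the diazo ketone, which the ring holds in the s-Z geometry, drives out N2 while the antiperiplanar bond from C10 to the carbonyl carbon shifts to C1, so that C1–C10 forms and the former carbonyl carbon leaves the ring as the exocyclic vinylketene 23, which methanol captures as the ester. The reaction type is the photochemical Wolff ring contraction of cyclic α-diazo ketones, which is also known for α′-diazo enones. Ring A is closed by a 1,2-shift that contracts the six-membered ring to a five-membered one and not by cyclisation of a chain, so no ring-closure rule is at stake. The only new stereocentre, C1, arises on protonation of the ketene-derived enol, is not controlled and is erased in step 12, while C3, C5 and C6 are spectators. The shift must be faster than O–H insertion into methanol and faster than attack of a free carbene on C9=C10, which the locked s-Z geometry and direct irradiation without sensitiser or metal favour; kinetic α-protonation keeps the alkene at C9=C10, and a conjugated C1=C10 isomer would give the same dienolate in step 12.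

Step 12
Reactants: 24 C1 methyl ester
Product: 25 C1 α-hydroxy ester (hydroxyl drawn β; ester α)
Conditions: KHMDS, THF, −78 °C; then 2-(benzenesulfonyl)-3-phenyloxaziridine, −78 °C
Reagents that add atoms: 2-(benzenesulfonyl)-3-phenyloxaziridine, O=S(=O)(c1ccccc1)N1OC1c1ccccc1
Why: In this enolate hydroxylation with a Davis oxaziridine the doubly activated C1–H is removed from either epimer and the extended enolate reacts at its α carbon C1 because the γ carbon C9 is fully substituted; the new C1 centre is erased in step 14.

Step 13
Reactants: 25 α-hydroxy ester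
Product: 26 C1 tertiary alcohol bearing a CH2OH group (1,2-diol)
Conditions: LiAlH4, Et2O, 0 °C; Fieser work-up
Reagents that add atoms: none
Why: Hydride reduction takes the hindered ester to the primary alcohol, where saponification would be slow, and leaves the acetonide and the tetrasubstituted alkene alone.

Step 14
Reactants: 26 1,2-diol
Product: 27 hydroazulenone (C1=O conjugated with C9=C10; 5α,6α-acetonide)
Conditions: NaIO4, THF/H2O, 0 °C → rt
Reagents that add atoms: none
Why: Malaprade glycol cleavage removes, as formaldehyde, the carbon that the Wolff step pushed out of the ring and keeps the C1 oxygen as the cyclopentenone carbonyl group.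

Step 15
Reactants: 27 cyclopentenone
Product: 28 (1S)-allylic alcohol (C1-OH α; 5α,6α-acetonide)
Conditions: (R)-Me-CBS oxazaborolidine, BH3·SMe2, THF, −30 °C
Reagents that add atoms: none
Why: In this Corey–Bakshi–Shibata reduction the α-isopropyl alkenyl branch (C10) acts as the large group and C2H2 as the small group, so the (R)-catalyst delivers hydride in 1,2-fashion to the β face of C1=O and sets C1 as S with its oxygen α.

Step 16
Reactants: 29 angelic acid (two equivalents)
Product: 30 angelic anhydride
Conditions: DCC (0.5 equiv), CH2Cl2, 0 °C → rt
Reagents that add atoms: none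
Why: Carbodiimide dehydration of a carboxylic acid to its symmetrical anhydride needs no nucleophilic catalyst and so leaves the Z alkene in place.

Step 17
Reactants: 28 allylic alcohol; 30 angelic anhydride
Product: 31 C1α-angelate with the 5α,6α-acetonide
Conditions: LiHMDS, THF, −78 °C; then 30, −78 → 0 °C
Reagents that add atoms: none
Why: Acylation of a lithium alkoxide with the anhydride is fast at low temperature and avoids DMAP-type catalysts, whose conjugate addition would turn angelate into tiglate; only the O–H bond at C1 is broken.

Step 18
Reactants: 31 C1 angelate acetonide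
Product: 32 C1α-angelate 5α,6α-diol
Conditions: AcOH/THF/H2O (3:1:1), 40 °C
Reagents that add atoms: none
Why: Mild acid hydrolysis cleaves the acetonide, and because a carboxylate is a poor leaving group in this medium the allylic C1 ester should not ionise.

Step 19
Reactants: 32 diol
Product: 33 C5 ketone with free tertiary C6α-OH (α-ketol) and C1α-angelate
Conditions: IBX, DMSO, rt
Reagents that add atoms: none
Why: IBX oxidises the secondary alcohol of a 1,2-diol to the α-ketol without glycol cleavage and cannot touch the tertiary hydroxyl group, so the relay centre C5 disappears.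

Step 20
Reactants: 33 α-ketol; 30 angelic anhydride
Product: 34 CNP0193302.1, the (1S,3R,6S)-1,6-bis-angelate of the 5-oxo-hydroazulene
Conditions: LiHMDS (1.0 equiv), THF, −78 °C; then 30, −78 → 0 °C
Reagents that add atoms: none
Why: In this alkoxide acylation one equivalent of base removes the most acidic proton (the ketol O–H) and the anhydride traps the alkoxide at low temperature before enolisation or α-ketol rearrangement can set in; C6 keeps its configuration since only O–H is broken.

Compound list
1 | methacrolein | C=C(C)C=O | starting material
2 | (2-methylallyl)magnesium chloride | C=C(C)C[Mg]Cl | starting material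
3 | (±)-2,5-dimethylhexa-1,5-dien-3-ol | C=C(C)CC(O)C(C)=C | intermediate
4 | (1R)-3-methyl-1-[(2S)-2-methyloxiran-2-yl]but-3-en-1-ol | C=C(C)C[C@@H](O)[C@]1(C)CO1 | intermediate
5 | allylmagnesium chloride | C=CC[Mg]Cl | starting material
6 | (4R,5S)-2,5-dimethylnona-1,8-diene-4,5-diol | C=CCC[C@](C)(O)[C@H](O)CC(C)=C | intermediate
7 | (4S,5R)-4-(but-3-enyl)-2,2,4-trimethyl-5-(2-methylallyl)-1,3-dioxolane | C=CCC[C@]1(C)OC(C)(C)O[C@@H]1CC(C)=C | intermediate
8 | ring-B cycloheptene (C3=C9), cis-fused 5α,6α-acetonide | CC1=CCC[C@]2(C)OC(C)(C)O[C@@H]2C1 | intermediate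
9 | C9β-alkylborane (drawn as RBH2; C3 methyl α) | C[C@H]1C[C@H]2OC(C)(C)O[C@@]2(C)CC[C@@H]1B | intermediate
10 | C9β-cycloheptanol (C3 methyl α) | C[C@H]1C[C@H]2OC(C)(C)O[C@@]2(C)CC[C@@H]1O | intermediate
11 | 2-methylcycloheptanone of ring B (C9=O; C3 epimerisable, drawn methyl α) | C[C@H]1C[C@H]2OC(C)(C)O[C@@]2(C)CCC1=O | intermediate
12 | (R)-1-phenylethylamine | C[C@@H](N)c1ccccc1 | starting material
13 | 5-methylhex-1-en-3-one | C=CC(=O)CC(C)C | starting material
14 | C9 N-[(R)-1-phenylethyl]imine of 11 (C=N isomers and enamine tautomers equilibrate) | C[C@H]1C[C@H]2OC(C)(C)O[C@@]2(C)CCC1=N[C@H](C)c1ccccc1 | intermediate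
15 | Michael adduct imine (C3 quaternary, methyl α) | CC(C)CC(=O)CC[C@]1(C)C[C@H]2OC(C)(C)O[C@@]2(C)CCC1=N[C@H](C)c1ccccc1 | intermediate
16 | C3-quaternary 1,5-diketone | CC(C)CC(=O)CC[C@]1(C)C[C@H]2OC(C)(C)O[C@@]2(C)CCC1=O | intermediate
17 | aldol ketol (C9-OH, C10-H; these two centres undefined, lost on dehydration) | CC(C)C1C(=O)CC[C@]2(C)C[C@H]3OC(C)(C)O[C@@]3(C)CCC12O | intermediate
18 | bicyclic enone (six-membered ring on ring B, isopropyl on C10) | O=C1CC[C@]2(C)C[C@H]3OC(C)(C)O[C@@]3(C)CCC2=C1C(C)C | intermediate
19 | 4-acetamidobenzenesulfonyl azide | CC(=O)Nc1ccc(cc1)S(=O)(=O)N=[N+]=[N-] | starting material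
20 | C1-trifluoroacetyl enone (drawn as diketo tautomer, C1 enolised) | O=C(C1C[C@]2(C)C[C@H]3OC(C)(C)O[C@@]3(C)CCC2=C(C(C)C)C1=O)C(F)(F)F | intermediate
21 | α′-diazo enone | [N-]=[N+]=C1C[C@]2(C)C[C@H]3OC(C)(C)O[C@@]3(C)CCC2=C(C(C)C)C1=O | intermediate
22 | methanol | CO | starting material
23 | vinylketene exocyclic at C1 of ring A | O=C=C1C[C@]2(C)C[C@H]3OC(C)(C)O[C@@]3(C)CCC2=C1C(C)C | intermediate
24 | hydroazulene C1 methyl ester (ester drawn α) | COC(=O)[C@H]1C[C@]2(C)C[C@H]3OC(C)(C)O[C@@]3(C)CCC2=C1C(C)C | intermediate
25 | C1 α-hydroxy ester (OH drawn β) | COC(=O)[C@@]1(O)C[C@]2(C)C[C@H]3OC(C)(C)O[C@@]3(C)CCC2=C1C(C)C | intermediate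
26 | C1 hydroxy, C1 hydroxymethyl diol | OC[C@@]1(O)C[C@]2(C)C[C@H]3OC(C)(C)O[C@@]3(C)CCC2=C1C(C)C | intermediate
27 | hydroazulenone (C1=O) | O=C1C[C@]2(C)C[C@H]3OC(C)(C)O[C@@]3(C)CCC2=C1C(C)C | intermediate
28 | (1S)-allylic alcohol (OH α) | O[C@H]1C[C@]2(C)C[C@H]3OC(C)(C)O[C@@]3(C)CCC2=C1C(C)C | intermediate
29 | angelic acid, (Z)-2-methylbut-2-enoic acid | C/C=C(/C)C(=O)O | starting material
30 | angelic anhydride | C/C=C(/C)C(=O)OC(=O)/C(C)=C\C | intermediate
31 | C1α-angelate, 5α,6α-acetonide | C/C=C(/C)C(=O)O[C@H]1C[C@]2(C)C[C@H]3OC(C)(C)O[C@@]3(C)CCC2=C1C(C)C | intermediate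
32 | C1α-angelate, 5α,6α-diol | C/C=C(/C)C(=O)O[C@H]1C[C@]2(C)C[C@@H](O)[C@@](C)(O)CCC2=C1C(C)C | intermediate
33 | C1α-angelate, C5 ketone, C6α-OH | C/C=C(/C)C(=O)O[C@H]1C[C@]2(C)CC(=O)[C@@](C)(O)CCC2=C1C(C)C | intermediate
34 | CNP0193302.1, (1S,3R,6S)-bis-angelate | C/C=C(/C)C(=O)O[C@H]1C[C@]2(C)CC(=O)[C@@](C)(OC(=O)/C(C)=C\C)CCC2=C1C(C)C | target

Total steps: 20. Longest linear sequence: 19 (steps 1–15 and 17–20); step 16 is a one-step side branch.

Steps most likely to fail

Step 20. Acylation of the hindered tertiary ketol alkoxide may be too slow. Enolisation toward C4, α-ketol rearrangement or Z-to-E isomerisation on forcing could then take over. The fallback sets out from 33 and builds the angelate on the oxygen instead of transferring it.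
- Steglich esterification with the slim but-2-ynoic acid (DCC, DMAP, CH2Cl2; no alkene geometry is at stake) should give the C6 but-2-ynoate F1.
- Syn-hydrostannation (Bu3SnH, Pd(PPh3)4, THF) places tin on the α carbon and hydrogen on the β carbon and should give the C6 (E)-2-(tributylstannyl)but-2-enoate F2.
- Stille methylation (MeI, Pd2(dba)3, P(2-furyl)3, CuI, DMF) replaces tin by methyl with retention. That is the Z geometry, and the route is rejoined at 34.

Step 9. The aldol equilibrium may stay on the side of the open diketone, or dehydration may stall, because the nucleophilic carbon carries isopropyl and the C9 ketone is neopentyl. The fallback sets out from 11 and brings in the isopropyl group after ring closure.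
- Imine 14 is treated with but-3-en-2-one in place of 13 to give the methyl ketone adduct imine F3.
- Aqueous AcOH hydrolyses F3 to the 3-oxobutyl diketone F4.
- NaOMe in MeOH closes the unhindered aldol condensation to the enone with hydrogen on C10, F5.
- Iodination (I2, pyridine, CH2Cl2) should give the C10 iodo enone F6.
- Suzuki–Miyaura coupling with isopropenylboronic acid pinacol ester (PdCl2(dppf), K3PO4, dioxane/H2O) should give the C10 isopropenyl dienone F7.
- Hydrogenation over RhCl(PPh3)3 saturates only the 1,1-disubstituted alkene and comes back to the route at 18.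

Step 15. Facial selectivity of hydride delivery may be poor if catalyst and substrate are mismatched, since the two faces of C1=O differ only as CH3 against CH2 on C3. The fallback sets out from 27 and makes both epimers useful.
- Luche reduction (NaBH4, CeCl3·7H2O, MeOH, −78 °C) gives the allylic alcohols under substrate control.
- Any 28 formed goes on through step 17.
- The C1β-alcohol F8 is esterified with angelic acid 29 under Mitsunobu conditions (PPh3, DIAD, toluene, 0 °C) with inversion at C1, which comes back to the route at 31.

Further compounds
F1 | step 20 | C6 but-2-ynoate of 33 | C/C=C(/C)C(=O)O[C@H]1C[C@]2(C)CC(=O)[C@@](C)(OC(=O)C#CC)CCC2=C1C(C)C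
F2 | step 20 | C6 (E)-2-(tributylstannyl)but-2-enoate | C/C=C(/C)C(=O)O[C@H]1C[C@]2(C)CC(=O)[C@@](C)(OC(=O)/C([Sn](CCCC)(CCCC)CCCC)=C\C)CCC2=C1C(C)C
F3 | step 9 | methyl ketone adduct imine | CC(=O)CC[C@]1(C)C[C@H]2OC(C)(C)O[C@@]2(C)CCC1=N[C@H](C)c1ccccc1
F4 | step 9 | 3-oxobutyl diketone | CC(=O)CC[C@]1(C)C[C@H]2OC(C)(C)O[C@@]2(C)CCC1=O
F5 | step 9 | bicyclic enone with hydrogen on C10 | O=C1CC[C@]2(C)C[C@H]3OC(C)(C)O[C@@]3(C)CCC2=C1
F6 | step 9 | C10 iodo enone | O=C1CC[C@]2(C)C[C@H]3OC(C)(C)O[C@@]3(C)CCC2=C1I
F7 | step 9 | C10 isopropenyl dienone | O=C1CC[C@]2(C)C[C@H]3OC(C)(C)O[C@@]3(C)CCC2=C1C(C)=C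
F8 | step 15 | C1β-alcohol (C1 epimer of 28) | O[C@@H]1C[C@]2(C)C[C@H]3OC(C)(C)O[C@@]3(C)CCC2=C1C(C)C
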